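Two numbers are asked of the flask, and the quick reply rests on one closed-form law.

| setting | noon | summer | winter | flask |
|---|---|---|---|---|
| starting material | 5.5 mM | 8.2 mM | 11 mM | 11 mM |
| second substrate | 55 mM | 55 mM | 55 mM | 55.0 mM |
| enzyme | 1.1 µM | 1.1 µM | 1.7 µM | 1.1 µM |
| remark | run made earlier | run made earlier | run made earlier |  |

| run | time / min | product / % | starting material / % |
|---|---|---|---|
| noon | 5.00 | 47.0 | 51.6 |
| noon | 8.00 | 69.3 | 30.5 |
| noon | 12.0 | 90.3 | 9.4 |
| noon | 20.0 | 98.3 | 0 |
| noon | 40.0 | 100.2 | 0 |
| noon | 60.0 | 101.0 | 0 |
| summer | 4.00 | 27.7 | 74.4 |
| summer | 12.0 | 76.8 | 27.0 |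
| summer | 20.0 | 99.6 | 0 |
| summer | 30.0 | 99.8 | 0.1 |
| summer | 50.0 | 99.5 | 0 |
| summer | 60.0 | 99.0 | 1.6 |
| winter | 5.00 | 39.1 | 60.5 |
| winter | 15.0 | 95.5 | 3.7 |
| winter | 30.0 | 102.6 | 0 |
| winter | 40.0 | 100.5 | 0 |
| winter | 60.0 | 99.4 | 0.8 |

(scatter of a reading: 1 percentage point)

- apparent order in enzyme when 20% of the starting material are converted (percent change of the rate of making product for one percent more enzyme charged)
- apparent order in second substrate when 20% of the starting material are converted (percent change of the rate of making product for one percent more second substrate charged)

- no earlier run changes the charge of second substrate; that part of a forecast is a guess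

The reckoning here takes a saturation law for the runs, and its integral says that top rate times elapsed time equals the starting material consumed plus a saturation constant times the logarithm of charged over left. The noon and summer runs share an enzyme charge and both were read at 12.0 min, so subtracting one from the other gives 0.951 mM as the saturation constant, the amount of starting material at which the rate stands at half of the top rate (the apparent Michaelis constant at this charge of second substrate), a reading that carries the scatter. The noon run then gives a top rate of 0.603 mM min⁻¹, and the winter reading at 15.0 min gives 0.915 mM min⁻¹, so this reckoning puts the enzyme order at 0.960.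

The forecast says 0.95 in enzyme and, with no run changing the second substrate, guesses 0.3, calling that substrate “probably partly saturated at 55 mM”.

The flask gives 1.0 in enzyme and 0.26 in second substrate, and at 0.100 h ternary complex, the resting state at that moment, holds 67.3% of the enzyme charged, against 20.9% as starting complex and 11.8% free.

    ternary complex → enzyme + product (k = 12.4 s⁻¹)
    starting material + enzyme ⇌ starting complex (K = 530 M⁻¹, k = 16600 M⁻¹ s⁻¹)
    second substrate + starting complex ⇌ ternary complex (K = 78.6 M⁻¹, k = 3760 M⁻¹ s⁻¹)

With the saturation constant and the noon top rate, the closed form puts 20% conversion in the flask at 0.0667 h, and the flask reaches it at 0.0640 h.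

(The data were generated by integration on assumed constants; noise was put on by code.)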